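**Retrosynthetic overview**
1. Target 24 ⇐ silyl ether 23 ⇐ bromohydrin 20 ⇐ epoxide 19 ⇐ cyclohexene 18. The trans-diequatorial Br/Cl pair is built by a bromonium relay, because direct BrCl addition to the ring alkene is expected to give the trans-diaxial isomer.
2. Oxane ring (second ring formed) ⇐ 6-endo bromoetherification of diol 16.
3. Tertiary carbinol of 16 ⇐ chelation-controlled homoprenyl Grignard addition to β-hydroxy methyl ketone 12 ⇐ Weinreb amide 10.
4. Cyclohexene (first ring formed) ⇐ ring-closing metathesis of syn-aldol adduct 8.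
5. Key C–C bond C1′–C6′ ⇐ intermolecular Evans boron aldol of imide 3 with 3-methylbut-3-enal 5.

Notation: oxane atoms are O1, C2–C6; the carbocycle is C1′ (bears the oxane), C2′, C3′ (CHBr), C4′ (C(Cl)CH3), C5′, C6′ (CHOH). "Upper face" is the face opposite the C1′ and C6′ substituents.

**Route**

Step 1
Reactants: 1 (4R)-4-benzyl-1,3-oxazolidin-2-one; 2 pent-4-enoyl chloride
Product: 3 (4R)-4-benzyl-3-(pent-4-enoyl)-1,3-oxazolidin-2-one
Conditions: Et3N, DMAP (cat.), CH2Cl2, 0 °C → rt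
Reagents that add atoms: none
Why: N-acylation of the oxazolidinone by the acid chloride under nucleophilic (DMAP) catalysis, leaving the auxiliary stereocentre untouched.

Step 2
Reactants: 4 3-methylbut-3-en-1-ol
Product: 5 3-methylbut-3-enal (kept as a cold CH2Cl2 solution and used at once)
Conditions: Dess–Martin periodinane, CH2Cl2, 0 °C → rt
Reagents that add atoms: none
Why: Dess–Martin oxidation gives the β,γ-unsaturated aldehyde under non-basic conditions, and immediate use avoids isomerisation to the conjugated enal.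

Step 3
Reactants: 3 (4R)-4-benzyl-3-(pent-4-enoyl)-1,3-oxazolidin-2-one; 5 3-methylbut-3-enal
Product: 8 (4R)-4-benzyl-3-[(2R,3S)-3-hydroxy-5-methyl-2-(prop-2-en-1-yl)hex-5-enoyl]-1,3-oxazolidin-2-one, via Z-dibutylboron enolate 6 (not isolated), via dibutylboron aldolate 7 (not isolated)
Conditions: Bu2BOTf, i-Pr2NEt, CH2Cl2, −78 → 0 °C; then 5, −78 → 0 °C; pH 7 buffer, MeOH, 30% H2O2, 0 °C
Reagents that add atoms: none
Why: Evans syn-aldol reaction in which the Z-boron enolate 6 reacts through a Zimmerman–Traxler chair on the face opposite the benzyl group of the (R)-auxiliary, setting C1′ (R) and C6′ (S) in the 2,3-syn sense that becomes cis on the ring.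

Step 4
Reactants: 8 (4R)-4-benzyl-3-[(2R,3S)-3-hydroxy-5-methyl-2-(prop-2-en-1-yl)hex-5-enoyl]-1,3-oxazolidin-2-one
Product: 9 (4R)-4-benzyl-3-{[(1R,6S)-6-hydroxy-4-methylcyclohex-3-en-1-yl]carbonyl}-1,3-oxazolidin-2-one
Conditions: second-generation Grubbs catalyst (3 mol %), CH2Cl2 (0.01 M), 40 °C
Reagents that add atoms: none
Why: Ring-closing olefin metathesis of the allyl and methallyl termini releases ethene and closes the trisubstituted cyclohexene without touching the two stereocentres, which end up cis.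

Step 5
Reactants: 9 (4R)-4-benzyl-3-{[(1R,6S)-6-hydroxy-4-methylcyclohex-3-en-1-yl]carbonyl}-1,3-oxazolidin-2-one
Product: 10 (1R,6S)-6-hydroxy-N-methoxy-N,4-dimethylcyclohex-3-ene-1-carboxamide
Conditions: MeNH(OMe)·HCl, AlMe3, CH2Cl2, −15 → 0 °C; H2O work-up
Reagents that add atoms: N,O-dimethylhydroxylamine hydrochloride, CNOC.Cl
Why: Weinreb transamination by the aluminium amide, assisted by the free β-hydroxyl, cleaves the auxiliary (recovered) without epimerising C1′.

Step 6
Reactants: 10 (1R,6S)-6-hydroxy-N-methoxy-N,4-dimethylcyclohex-3-ene-1-carboxamide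
Product: 12 1-[(1R,6S)-6-hydroxy-4-methylcyclohex-3-en-1-yl]ethan-1-one, via magnesium hemiaminal chelate 11 (not isolated)
Conditions: MeMgBr (3 equiv), THF, −20 → 0 °C; cold aq. NH4Cl
Reagents that add atoms: methylmagnesium bromide, C[Mg]Br
Why: Weinreb ketone synthesis in which the chelated tetrahedral adduct 11 survives until work-up, so only one methyl is delivered and C1′ is not enolised.

Step 7
Reactants: 13 5-bromo-2-methylpent-2-ene
Product: 14 (4-methylpent-3-en-1-yl)magnesium bromide (titrated ethereal solution, used directly)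
Conditions: Mg, I2 (cat.), Et2O, reflux
Reagents that add atoms: magnesium, [Mg]
Why: Grignard formation by Mg insertion into a primary homoallylic bromide.

Step 8
Reactants: 12 1-[(1R,6S)-6-hydroxy-4-methylcyclohex-3-en-1-yl]ethan-1-one; 14 (4-methylpent-3-en-1-yl)magnesium bromide
Product: 16 (1S,6R)-6-[(2S)-2-hydroxy-6-methylhept-5-en-2-yl]-3-methylcyclohex-3-en-1-ol, via bromomagnesium alkoxide chelate 15 (not isolated)
Conditions: 14 (3 equiv), Et2O/CH2Cl2, −78 → −20 °C; aq. NH4Cl
Reagents that add atoms: none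
Why: Chelation-controlled Grignard 1,2-addition (Cram-chelate type) in which alkoxide 15 holds the ketone in a six-membered Mg chelate cis-fused to the ring and the nucleophile attacks the carbonyl face away from the C2′ methylene, giving the (2S) tertiary alcohol.

Step 9
Reactants: 16 (1S,6R)-6-[(2S)-2-hydroxy-6-methylhept-5-en-2-yl]-3-methylcyclohex-3-en-1-ol
Product: 17 (1S,6R)-6-[(2S,5R)-5-bromo-2,6,6-trimethyloxan-2-yl]-3-methylcyclohex-3-en-1-ol
Conditions: TBCO (1.1 equiv), MeNO2, 0 °C → rt, dark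
Reagents that add atoms: 2,4,4,6-tetrabromocyclohexa-2,5-dien-1-one (TBCO), O=C1C(Br)=CC(Br)(Br)C=C1Br
Why: Bromonium-induced 6-endo (Markovnikov) bromoetherification by the tertiary hydroxyl through a chair transition state with the carbocycle equatorial, the C2 methyl axial and anti addition placing Br equatorial, which sets C5 (R) trans to the carbocycle while the ring alkene has no hydroxyl placed for a strain-free closure.

Step 10
Reactants: 17 (1S,6R)-6-[(2S,5R)-5-bromo-2,6,6-trimethyloxan-2-yl]-3-methylcyclohex-3-en-1-ol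
Product: 18 tert-butyl({(1S,6R)-6-[(2S,5R)-5-bromo-2,6,6-trimethyloxan-2-yl]-3-methylcyclohex-3-en-1-yl}oxy)dimethylsilane
Conditions: TBSOTf, 2,6-lutidine, CH2Cl2, −78 → 0 °C
Reagents that add atoms: tert-butyldimethylsilyl trifluoromethanesulfonate, CC(C)(C)[Si](C)(C)OS(=O)(=O)C(F)(F)F
Why: Silyl ether formation on the only free hydroxyl with the silyl triflate, affecting no stereocentre and removing the OH that would otherwise direct the peracid and compete in the chlorination.

Step 11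
Reactants: 18 tert-butyl({(1S,6R)-6-[(2S,5R)-5-bromo-2,6,6-trimethyloxan-2-yl]-3-methylcyclohex-3-en-1-yl}oxy)dimethylsilane
Product: 19 tert-butyl({(1S,3S,4R,6R)-4-[(2S,5R)-5-bromo-2,6,6-trimethyloxan-2-yl]-1-methyl-7-oxabicyclo[4.1.0]heptan-3-yl}oxy)dimethylsilane (epoxide on the upper face)
Conditions: mCPBA, CH2Cl2, 0 °C
Reagents that add atoms: 3-chloroperoxybenzoic acid, OOC(=O)c1cccc(Cl)c1
Why: Prilezhaev epoxidation in which the peracid attacks the alkene face anti to the axial C6′ silyloxy group (the oxanyl group sits equatorial), giving the upper-face epoxide (C3′ R, C4′ S), separable from any minor lower-face isomer.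

Step 12
Reactants: 19 tert-butyl({(1S,3S,4R,6R)-4-[(2S,5R)-5-bromo-2,6,6-trimethyloxan-2-yl]-1-methyl-7-oxabicyclo[4.1.0]heptan-3-yl}oxy)dimethylsilane
Product: 20 (1R,2R,4S,5R)-2-bromo-5-[(2S,5R)-5-bromo-2,6,6-trimethyloxan-2-yl]-4-{[tert-butyl(dimethyl)silyl]oxy}-2-methylcyclohexan-1-ol
Conditions: HBr (1.1 equiv, solution in CH2Cl2), CH2Cl2, −78 °C
Reagents that add atoms: hydrogen bromide, Br
Why: Acid-mediated epoxide opening that is both Markovnikov and trans-diaxial (Fürst–Plattner), so bromide attacks the tertiary C4′ from the lower face with inversion and leaves the axial C3′ alcohol on the upper face.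

Step 13
Reactants: 20 (1R,2R,4S,5R)-2-bromo-5-[(2S,5R)-5-bromo-2,6,6-trimethyloxan-2-yl]-4-{[tert-butyl(dimethyl)silyl]oxy}-2-methylcyclohexan-1-ol
Product: 23 tert-butyl({(1S,2R,4S,5S)-4-bromo-2-[(2S,5R)-5-bromo-2,6,6-trimethyloxan-2-yl]-5-chloro-5-methylcyclohexyl}oxy)dimethylsilane, via chlorosulfite ester 21 (not isolated), via lower-face bromonium chloride 22 (not isolated)
Conditions: SOCl2, pyridine, CH2Cl2, −40 → 0 °C
Reagents that add atoms: thionyl chloride, ClS(Cl)=O
Why: Deoxychlorination with neighbouring-group participation in which chlorosulfite 21 ionises with anti-periplanar bromine assistance to the lower-face bromonium ion 22 and chloride opens it at the tertiary C4′ from the upper face (Markovnikov), so Br ends at C3′ (S) and Cl at C4′ (S), trans to each other.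

Step 14
Reactants: 23 tert-butyl({(1S,2R,4S,5S)-4-bromo-2-[(2S,5R)-5-bromo-2,6,6-trimethyloxan-2-yl]-5-chloro-5-methylcyclohexyl}oxy)dimethylsilane
Product: 24 (1S,2R,4S,5S)-4-bromo-2-[(2S,5R)-5-bromo-2,6,6-trimethyloxan-2-yl]-5-chloro-5-methylcyclohexan-1-ol
Conditions: HF·pyridine, THF, 0 °C → rt
Reagents that add atoms: none
Why: Fluoride-mediated desilylation under acidic, non-basic conditions leaves the tertiary chloride and both bromides untouched and releases the target.

**Compound list**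
1 | (4R)-4-benzyl-1,3-oxazolidin-2-one | O=C1N[C@H](Cc2ccccc2)CO1 | starting material
2 | pent-4-enoyl chloride | C=CCCC(Cl)=O | starting material
3 | (4R)-4-benzyl-3-(pent-4-enoyl)-1,3-oxazolidin-2-one | C=CCCC(=O)N1[C@H](Cc2ccccc2)COC1=O | intermediate
4 | 3-methylbut-3-en-1-ol | CC(=C)CCO | starting material
5 | 3-methylbut-3-enal | CC(=C)CC=O | intermediate
6 | Z-dibutylboron enolate of 3, (4R)-4-benzyl-3-[(1Z)-1-(dibutylboranyloxy)penta-1,4-dien-1-yl]-1,3-oxazolidin-2-one | C=CC/C=C(\OB(CCCC)CCCC)N1[C@H](Cc2ccccc2)COC1=O | intermediate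
7 | dibutylboron aldolate (O-dibutylboranyl derivative of 8) | C=CC[C@H]([C@@H](OB(CCCC)CCCC)CC(C)=C)C(=O)N1[C@H](Cc2ccccc2)COC1=O | intermediate
8 | (4R)-4-benzyl-3-[(2R,3S)-3-hydroxy-5-methyl-2-(prop-2-en-1-yl)hex-5-enoyl]-1,3-oxazolidin-2-one | C=CC[C@H]([C@@H](O)CC(C)=C)C(=O)N1[C@H](Cc2ccccc2)COC1=O | intermediate
9 | (4R)-4-benzyl-3-{[(1R,6S)-6-hydroxy-4-methylcyclohex-3-en-1-yl]carbonyl}-1,3-oxazolidin-2-one | O=C([C@@H]1CC=C(C)C[C@@H]1O)N1[C@H](Cc2ccccc2)COC1=O | intermediate
10 | (1R,6S)-6-hydroxy-N-methoxy-N,4-dimethylcyclohex-3-ene-1-carboxamide | CON(C)C(=O)[C@@H]1CC=C(C)C[C@@H]1O | intermediate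
11 | magnesium hemiaminal chelate (bis-bromomagnesium salt of the tetrahedral adduct of 10 and MeMgBr) | CON(C)C(C)(O[Mg]Br)[C@@H]1CC=C(C)C[C@@H]1O[Mg]Br | intermediate
12 | 1-[(1R,6S)-6-hydroxy-4-methylcyclohex-3-en-1-yl]ethan-1-one | CC(=O)[C@@H]1CC=C(C)C[C@@H]1O | intermediate
13 | 5-bromo-2-methylpent-2-ene | CC(C)=CCCBr | starting material
14 | (4-methylpent-3-en-1-yl)magnesium bromide | CC(C)=CCC[Mg]Br | intermediate
15 | bromomagnesium alkoxide chelate of 12 | CC(=O)[C@@H]1CC=C(C)C[C@@H]1O[Mg]Br | intermediate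
16 | (1S,6R)-6-[(2S)-2-hydroxy-6-methylhept-5-en-2-yl]-3-methylcyclohex-3-en-1-ol | CC(C)=CCC[C@](C)(O)[C@@H]1CC=C(C)C[C@@H]1O | intermediate
17 | (1S,6R)-6-[(2S,5R)-5-bromo-2,6,6-trimethyloxan-2-yl]-3-methylcyclohex-3-en-1-ol | CC1(C)O[C@](C)([C@@H]2CC=C(C)C[C@@H]2O)CC[C@H]1Br | intermediate
18 | tert-butyl({(1S,6R)-6-[(2S,5R)-5-bromo-2,6,6-trimethyloxan-2-yl]-3-methylcyclohex-3-en-1-yl}oxy)dimethylsilane | CC1(C)O[C@](C)([C@@H]2CC=C(C)C[C@@H]2O[Si](C)(C)C(C)(C)C)CC[C@H]1Br | intermediate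
19 | tert-butyl({(1S,3S,4R,6R)-4-[(2S,5R)-5-bromo-2,6,6-trimethyloxan-2-yl]-1-methyl-7-oxabicyclo[4.1.0]heptan-3-yl}oxy)dimethylsilane | CC1(C)O[C@](C)([C@@H]2C[C@H]3O[C@@]3(C)C[C@@H]2O[Si](C)(C)C(C)(C)C)CC[C@H]1Br | intermediate
20 | (1R,2R,4S,5R)-2-bromo-5-[(2S,5R)-5-bromo-2,6,6-trimethyloxan-2-yl]-4-{[tert-butyl(dimethyl)silyl]oxy}-2-methylcyclohexan-1-ol | CC1(C)O[C@](C)([C@@H]2C[C@@H](O)[C@](C)(Br)C[C@@H]2O[Si](C)(C)C(C)(C)C)CC[C@H]1Br | intermediate
21 | chlorosulfite ester of 20 (O–S(=O)Cl on the C3′ oxygen) | CC1(C)O[C@](C)([C@@H]2C[C@@H](OS(Cl)=O)[C@](C)(Br)C[C@@H]2O[Si](C)(C)C(C)(C)C)CC[C@H]1Br | intermediate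
22 | bromonium chloride with Br bridging C3′ and C4′ on the lower face | CC1(C)O[C@](C)([C@@H]2C[C@@H]3[Br+][C@]3(C)C[C@@H]2O[Si](C)(C)C(C)(C)C)CC[C@H]1Br.[Cl-] | intermediate
23 | tert-butyl({(1S,2R,4S,5S)-4-bromo-2-[(2S,5R)-5-bromo-2,6,6-trimethyloxan-2-yl]-5-chloro-5-methylcyclohexyl}oxy)dimethylsilane | CC1(C)O[C@](C)([C@@H]2C[C@H](Br)[C@@](C)(Cl)C[C@@H]2O[Si](C)(C)C(C)(C)C)CC[C@H]1Br | intermediate
24 | (1S,2R,4S,5S)-4-bromo-2-[(2S,5R)-5-bromo-2,6,6-trimethyloxan-2-yl]-5-chloro-5-methylcyclohexan-1-ol | CC1(C)O[C@](C)([C@@H]2C[C@H](Br)[C@@](C)(Cl)C[C@@H]2O)CC[C@H]1Br | target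

**Step count**
Total steps: 14. Longest linear sequence: 12 (steps 1, 3, 4, 5, 6, 8, 9, 10, 11, 12, 13, 14); steps 2 and 7 are side branches.

**Three steps most likely to fail**

Step 13 (chlorination with 1,2-bromine shift). Chloride may instead open bromonium 22 at the secondary C3′ (the trans-diaxial mode), or the ion may lose a proton. The Markovnikov-versus-diaxial preference here is a mechanistic judgement, not a precedented result. Fallback, setting out from 20 and coming back at 23: run the chlorination with SOCl2 in Et2O without base at −20 °C so that the chlorosulfite collapses by internal return with bromine participation (net retention at C3′). This gives the trans-diaxial regioisomer tert-butyl({(1S,2R,4R,5R)-5-bromo-2-[(2S,5R)-5-bromo-2,6,6-trimethyloxan-2-yl]-4-chloro-5-methylcyclohexyl}oxy)dimethylsilane F1. Then heat F1 in toluene (80–110 °C) to induce the thermal diaxial-to-diequatorial 1,2-interchange of vicinal halogens: Br moves from C4′ to C3′ on the lower face and Cl from C3′ to C4′ on the upper face. This relieves the 1,3-diaxial Br/OSi contact and delivers 23.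

Step 9 (bromoetherification). The 5-exo oxolane, the C5 epimer and products from attack on the ring alkene can all erode the yield; yields for 2,2,6,6-tetrasubstituted oxanes by this reaction are typically modest. Fallback, setting out from 16 and coming back at 17: cyclise with Hg(OCOCF3)2 (1.0 equiv) in MeCN at −20 °C (Markovnikov 6-endo oxymercuration by the tertiary hydroxyl, Hg equatorial), then exchange with aq. KBr. This gives (1S,6R)-6-[(2S,5R)-5-(bromomercurio)-2,6,6-trimethyloxan-2-yl]-3-methylcyclohex-3-en-1-ol F2. Bromodemercuration of F2 with Br2 and LiBr in pyridine at 0 °C in the dark (retention) then gives 17.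

Step 8 (chelation-controlled addition). Enolisation of the methyl ketone or incomplete chelation would lower yield or diastereoselectivity. Fallback, setting out from 10 and coming back at 18, reverses the order of carbon introduction and relies on Felkin–Anh control:
- Silylate 10 (TBSOTf, 2,6-lutidine) to (1R,6S)-6-{[tert-butyl(dimethyl)silyl]oxy}-N-methoxy-N,4-dimethylcyclohex-3-ene-1-carboxamide F3.
- Add Grignard 14 (THF, 0 °C) to give 1-[(1R,6S)-6-{[tert-butyl(dimethyl)silyl]oxy}-4-methylcyclohex-3-en-1-yl]-5-methylhex-4-en-1-one F4.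
- Add MeMgBr in Et2O at −78 °C; with the non-chelating silyl ether, attack anti to the C6′ branch gives (2S)-2-[(1R,6S)-6-{[tert-butyl(dimethyl)silyl]oxy}-4-methylcyclohex-3-en-1-yl]-6-methylhept-5-en-2-ol F5.
- Bromoetherify F5 with TBCO as in step 9, which gives 18 directly and makes steps 9 and 10 unnecessary.

**Further compounds**
F1 | step 13 | tert-butyl({(1S,2R,4R,5R)-5-bromo-2-[(2S,5R)-5-bromo-2,6,6-trimethyloxan-2-yl]-4-chloro-5-methylcyclohexyl}oxy)dimethylsilane | CC1(C)O[C@](C)([C@@H]2C[C@@H](Cl)[C@](C)(Br)C[C@@H]2O[Si](C)(C)C(C)(C)C)CC[C@H]1Br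
F2 | step 9 | (1S,6R)-6-[(2S,5R)-5-(bromomercurio)-2,6,6-trimethyloxan-2-yl]-3-methylcyclohex-3-en-1-ol | CC1(C)O[C@](C)([C@@H]2CC=C(C)C[C@@H]2O)CC[C@H]1[Hg]Br
F3 | step 8 | (1R,6S)-6-{[tert-butyl(dimethyl)silyl]oxy}-N-methoxy-N,4-dimethylcyclohex-3-ene-1-carboxamide | CON(C)C(=O)[C@@H]1CC=C(C)C[C@@H]1O[Si](C)(C)C(C)(C)C
F4 | step 8 | 1-[(1R,6S)-6-{[tert-butyl(dimethyl)silyl]oxy}-4-methylcyclohex-3-en-1-yl]-5-methylhex-4-en-1-one | CC(C)=CCCC(=O)[C@@H]1CC=C(C)C[C@@H]1O[Si](C)(C)C(C)(C)C
F5 | step 8 | (2S)-2-[(1R,6S)-6-{[tert-butyl(dimethyl)silyl]oxy}-4-methylcyclohex-3-en-1-yl]-6-methylhept-5-en-2-ol | CC(C)=CCC[C@](C)(O)[C@@H]1CC=C(C)C[C@@H]1O[Si](C)(C)C(C)(C)C
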